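# Proposed total synthesis of CNP0290035.1 (compound 13)

## Analysis of the target

Compound 13 is (1S,4S,5R,8S)-8-(3,4-dihydroxyphenyl)-4-(3,4,5-trihydroxyphenyl)-3,7-dioxabicyclo[3.3.0]octan-2-one. A γ-lactone (C1, C2, O3, C4, C5) is fused along C1–C5 to a tetrahydrofuran (C1, C5, C6, O7, C8). The four stereocentres C8, C1, C5 and C4 are contiguous. H1 and H5 are cis (cis ring fusion) and both aryl groups sit on the convex face, so the C8 aryl is trans to the C2 carbonyl across the ether ring and the C4 aryl is trans to C6 across the lactone ring. This cis-fused, all-exo arrangement is the thermodynamically preferred one, and a trans-fused 5–5 lactone is out of reach, so one centre set by a reagent can in principle command the other three. The sensitive groups are the catechol and pyrogallol units (air oxidation, so protected until the last step), the two benzylic C–O bonds (C4–O3 of the lactone and C8–O7 of the ether, both ionizable in acid and open to hydrogenolysis) and the epimerizable C1–H. The difficulty is that the molecule is unsymmetrical twice over (two different arenes, one lactone ring and one ether ring), which rules out any dimerization logic, and that no chiral-pool piece maps onto it. The strategy rests on reading the ether ring as the aldehyde unit C8=O7 spanned by the three-carbon chain C1–C5–C6, whose central carbon C5 carries an exocyclic carbon (the site of C4) and whose terminus C1 carries the carboxyl carbon C2. That is the pattern of a trimethylenemethane cycloadduct of an aryl aldehyde.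

## Retrosynthetic reasoning

**13 to 12.** All five phenols are unmasked last, from the pentabenzyl ether 12. Uniform benzyl protection lets both aryl fragments come from purchasable aldehydes, survives every earlier step, and leaves by neutral hydrogenolysis, which suits an air-sensitive polyphenol.

**12 to 11.** The lactone is opened at O3–C4 together with the C5–H bond, giving the β,γ-unsaturated acid 11 with a C4=C5 styrene double bond. This is the one C–O bond of 12 that ionizes reversibly in any case. Forward, protonation at C5 gives the C4 benzylic cation and the C2 carboxyl captures it. C5 and C4 are then set by geometry and equilibration, relayed from C1, and need no reagent control.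

**11 to 10.** The acid comes from the methyl ester 10 by hydrolysis. The carboxyl carbon is carried at its final oxidation state from the first step.

**10 to 7 and 9.** The C4=C5 double bond is cut by a metathesis transform. The ring-bearing half is the methylene compound 7 and the aryl-bearing C4 comes from the styrene 9. This brings in the second arene late and convergently as a simple alkene, and the geometry of the new double bond is irrelevant because step 7 erases it.

**9 to 8.** The styrene is the methylenation product of the purchasable aldehyde 8.

**7 to 5 and 6.** This is the key disconnection: C1–C8 and C6–O7 are cut together. The ring atoms C8 and O7 are the carbonyl of aldehyde 6. The chain C1–C5–C6 with its exocyclic methylene and the ester on C1 is the ester-substituted trimethylenemethane unit stored in the silyl acetate 5. Forward, a chiral palladium catalyst has to generate the zwitterion, join its ester-bearing carbon to the aldehyde carbon, close the ether on the allyl terminus, and set C8 absolutely and C1 relative to it.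

**5 to 4 to 1 and 2 (through 3).** The acetate 5 comes from the hydroxy ester 4, and 4 from the bond between the vinylic carbon and the carbinol carbon: the alkenylmagnesium reagent 3 (from bromide 1) adds to the aldehyde group of glyoxylate 2. The ester is placed on the acetoxy-bearing carbon and silicon on the unsubstituted methylene. Ionization and desilylation give one delocalized complex whichever terminus carries the ester, and this arrangement is the one that two reliable steps reach. An arrangement with silicon and ester on the same carbon would require deprotonating an allylsilane next to an acetate and acylating it at the silyl-bearing carbon, which is not workable.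

## Alternatives that were turned down

**Alternative 1: double quinone methide cyclization.**
- Disconnection: both benzylic C–O bonds (O7–C8 and O3–C4) are cut, back to the open-chain hydroxy amide A1, (2R,3R)-2-[3-(benzyloxy)-4-hydroxybenzyl]-3-[3,5-bis(benzyloxy)-4-hydroxybenzyl]-4-hydroxy-N,N-dimethylbutanamide, with C1 and C5 already in place.
- Forward key step: Ag2O takes both para-hydroxybenzyl groups to the quinone methide level. The primary hydroxyl closes on C8, the amide oxygen closes on C4, and hydrolysis of the iminium ether gives the tribenzyl ether A2.
- For: ring size alone decides which oxygen attacks which carbon, and both benzylic centres form under the exo preference. The trans-dibenzyl array at C1/C5 comes from well-established butyrolactone alkylation chemistry; on this point the alternative is stronger than the chosen route, whose C1 and C5 depend on a new cycloaddition and a cation.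
- Against: each arene needs the para-hydroxyl free and the others benzylated, which costs selective protection steps on both fragments. The mono-ortho-alkoxy phenol is oxidized to a quinone methide far less cleanly than the 2,6-dialkoxy phenol, and both oxidations must succeed in one molecule beside another electron-rich phenol (radical coupling, over-oxidation). C1 and C5 still need a multistep auxiliary or chiral-pool sequence, and A2 still needs debenzylation.
- Comparison: clearly longer, with a stoichiometric oxidation of a polyphenol as its key step. The chosen route offers catalytic enantiocontrol, uniformly protected purchasable aldehydes and eight steps.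

**Alternative 2: intramolecular (2+2) photocycloaddition, then Baeyer–Villiger expansion.**
- Disconnection: C1–C5 and C2–C4 are cut, with O3 inserted afterwards. The precursor is the ether A3, in which the C8 stereocentre links an alkenyl pinacol boronate to a cinnamyl unit.
- Forward key step: visible-light triplet sensitization of the styrene by an iridium sensitizer closes C1–C5 first (ether ring) and then C2–C4, giving the cyclobutyl boronate A4. The boron-bearing carbon is then taken to the ketone oxidation level and a Baeyer–Villiger oxygen insertion on the aryl-bearing side gives the lactone.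
- For: the tether guarantees the cis ring fusion, the benzylic C4 migrates regioselectively and with retention, and no cation is ever formed next to C8. In this the alternative is stronger than the chosen route, which sets C5 and C4 through an equilibrating cation.
- Against: C8 must first be made enantioselectively in an ether that is both benzylic and allylic and therefore prone to ionization. The stepwise diradical gives no assurance for the C4 configuration or for the face selectivity relative to C8. Three redox operations are spent only to turn C2 into a lactone carbonyl, one of them a peracid oxidation beside five benzyloxyarenes.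
- Comparison: about ten or more steps. The chosen route carries C2 as a carboxyl from the first step.

**Alternative 3: carbonyl ylide (3+2) cycloaddition onto a chiral butenolide.**
- Disconnection: C1–C8 and C5–C6 are cut. The partners are the butenolide A5, (S)-5-[3,4,5-tris(benzyloxy)phenyl]furan-2(5H)-one, and the α-chloro silylmethyl ether A6 derived from aldehyde 6.
- Forward key step: CsF induces 1,3-elimination from A6. The resulting aryl-substituted 1,3-dipole adds to the butenolide double bond anti to the C4 aryl and gives A7, which is the same compound as 12.
- For: it is the most convergent plan. Two C–C bonds and three stereocentres form in one step, the product is already the penultimate compound, and the step count is lower than in the chosen route. On step economy and convergence this alternative is stronger.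
- Against: the γ-hydrogen of A5 is benzylic and vinylogously acidic, so fluoride can racemize it through the 2-oxyfuran, and its enantioselective preparation is not trivial. A6 is the chloride of an electron-rich benzylic acetal-type carbon and ionizes readily. Non-stabilized ylides give modest endo/exo control at C8.
- Comparison: the chosen route has more steps after ring formation, but all its intermediates are stable, the absolute configuration comes from a catalyst and not from a racemization-prone centre, and the late stereocentres are set under thermodynamic control.

Key step: step 3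

**Remarks on the chemistry**

- Assumption: the sense of induction of the phosphoramidite with an ester-substituted donor cannot be read from the parent reaction; the ligand antipode that delivers (2S,3S)-7 is taken, both antipodes being accessible.
- Assumption: methyl glyoxylate 2 is used as the purchased reagent and depolymerised by distillation immediately before use.

## Steps

**Step 1**
Reactants: 1 (2-bromoallyl)trimethylsilane; 2 methyl glyoxylate
Product: 4 methyl 2-hydroxy-3-[(trimethylsilyl)methyl]but-3-enoate (racemic), via alkenylmagnesium bromide 3 (not isolated)
Conditions: Mg, THF, rt; then added to 2 (2 equiv), THF, −78 °C; aq NH4Cl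
Reagents that add atoms: none
Why: Grignard formation from the vinyl bromide and 1,2-addition to the aldehyde carbonyl, which at −78 °C is far more electrophilic than the ester; inverse addition to excess 2 keeps the ester untouched. The new stereocentre is racemic and is erased in step 3.

**Step 2**
Reactants: 4 methyl 2-hydroxy-3-[(trimethylsilyl)methyl]but-3-enoate
Product: 5 methyl 2-acetoxy-3-[(trimethylsilyl)methyl]but-3-enoate (racemic)
Conditions: Ac2O, pyridine, DMAP (cat.), CH2Cl2, 0 °C
Reagents that add atoms: acetic anhydride, CC(=O)OC(C)=O
Why: DMAP-catalysed O-acetylation of a secondary alcohol; the conditions are too mild to move the double bond or to attack the allylsilane.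

**Step 3**
Reactants: 5 methyl 2-acetoxy-3-[(trimethylsilyl)methyl]but-3-enoate; 6 3,4-bis(benzyloxy)benzaldehyde
Product: 7 methyl (2S,3S)-2-[3,4-bis(benzyloxy)phenyl]-4-methylenetetrahydrofuran-3-carboxylate (aryl and ester trans)
Conditions: Pd(dba)2 (5 mol %), BINOL-derived phosphoramidite of trans-2,5-di(2-naphthyl)pyrrolidine (10 mol %), 5 (1.6 equiv), toluene, rt to 45 °C
Reagents that add atoms: none
Why: Zerovalent palladium ionizes the allylic acetate of 5 (both enantiomers give the same η3-allyl complex) and the acetate set free removes the silyl group, leaving the zwitterionic palladium trimethylenemethane complex whose negative charge rests on the ester-bearing carbon as an ester enolate. That carbon adds to the carbonyl carbon of 6 (bond C1–C8), and the alkoxide then attacks a CH2 terminus of the η3-allyl unit (bond C6–O7), an intramolecular allylic O-alkylation that closes the five-membered ether in the exo mode with respect to the departing palladium and leaves the double bond exocyclic. The closest known reactions are the palladium-catalysed asymmetric trimethylenemethane (3+2) cycloaddition of the unsubstituted donor with aryl aldehydes and the cycloadditions of acceptor-substituted (cyano) donors with alkenes and imines; this step combines the two. C8 is set inside the chiral pocket of the phosphoramidite-bound palladium, either in the C–C bond formation or, if that aldol-type addition is reversible, in the ring closure that selects one aldolate. C1 takes the configuration with the ester trans to the aryl group because that closure avoids eclipsing the two groups, and the acidic C1–H lets any cis isomer drift to the same trans ester. The step needs regioselectivity (ester-bearing carbon to the aldehyde carbon), secured by the charge being localized where the ester stabilizes it, and chemoselectivity for the aldehyde over self-reaction of the donor, helped by the excess of 5 and the non-polar solvent.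

**Step 4**
Reactants: 8 3,4,5-tris(benzyloxy)benzaldehyde
Product: 9 1,2,3-tris(benzyloxy)-5-vinylbenzene
Conditions: Ph3PCH3Br, KOtBu, THF, 0 °C to rt
Reagents that add atoms: methyltriphenylphosphonium bromide, C[P+](c1ccccc1)(c1ccccc1)c1ccccc1.[Br-]
Why: Wittig methylenation of an aryl aldehyde with the non-stabilized ylide; the benzyl ethers are inert.

**Step 5**
Reactants: 7 methyl (2S,3S)-2-[3,4-bis(benzyloxy)phenyl]-4-methylenetetrahydrofuran-3-carboxylate; 9 1,2,3-tris(benzyloxy)-5-vinylbenzene
Product: 10 methyl (2S,3S)-2-[3,4-bis(benzyloxy)phenyl]-4-[3,4,5-tris(benzyloxy)benzylidene]tetrahydrofuran-3-carboxylate (double-bond geometry left open)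
Conditions: second-generation Hoveyda–Grubbs catalyst (10 mol %), 9 (3 equiv), 1,4-benzoquinone (20 mol %), toluene, 80 °C, argon purge
Reagents that add atoms: none
Why: Olefin cross-metathesis of a 1,1-disubstituted alkene with a styrene to a trisubstituted alkene, driven by loss of ethylene; the styrene is used in excess because its homodimer re-enters only slowly, and benzoquinone suppresses ruthenium hydride isomerization of the exocyclic double bond. The geometry of the new alkene does not matter because step 7 passes through a planar cation.

**Step 6**
Reactants: 10 methyl (2S,3S)-2-[3,4-bis(benzyloxy)phenyl]-4-[3,4,5-tris(benzyloxy)benzylidene]tetrahydrofuran-3-carboxylate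
Product: 11 (2S,3S)-2-[3,4-bis(benzyloxy)phenyl]-4-[3,4,5-tris(benzyloxy)benzylidene]tetrahydrofuran-3-carboxylic acid
Conditions: LiOH·H2O, THF/MeOH/H2O, 0 °C to rt; then 1 M HCl to pH 3 at 0 °C
Reagents that add atoms: lithium hydroxide, [Li+].[OH-]
Why: Saponification of a methyl ester; once the carboxylate has formed the C1–H is no longer acidic, and any deprotonation before that point should return the same, more stable trans isomer on α-protonation.

**Step 7**
Reactants: 11 (2S,3S)-2-[3,4-bis(benzyloxy)phenyl]-4-[3,4,5-tris(benzyloxy)benzylidene]tetrahydrofuran-3-carboxylic acid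
Product: 12 (1S,4S,5R,8S)-8-[3,4-bis(benzyloxy)phenyl]-4-[3,4,5-tris(benzyloxy)phenyl]-3,7-dioxabicyclo[3.3.0]octan-2-one
Conditions: TFA (5 equiv), CH2Cl2, 0 °C to rt
Reagents that add atoms: none
Why: Acid-catalysed lactonization of a β,γ-unsaturated acid (intramolecular hydroacyloxylation of a styrene): protonation at C5 gives the C4 benzylic cation, stabilized by the tris(benzyloxy)phenyl ring, and the carboxyl group captures it (bond O3–C4). Protonation is reversible and only the cation whose C4 lies cis to the carboxyl can close, which fixes C5 as the cis-fused centre. The C4–O3 bond of the product re-ionizes under the same conditions, so C4 should settle with its aryl on the convex face.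

**Step 8**
Reactants: 12 (1S,4S,5R,8S)-8-[3,4-bis(benzyloxy)phenyl]-4-[3,4,5-tris(benzyloxy)phenyl]-3,7-dioxabicyclo[3.3.0]octan-2-one
Product: 13 (1S,4S,5R,8S)-8-(3,4-dihydroxyphenyl)-4-(3,4,5-trihydroxyphenyl)-3,7-dioxabicyclo[3.3.0]octan-2-one
Conditions: H2 (1 atm), 10% Pd/C, THF/MeOH, rt, stopped at full conversion; filtered and concentrated under argon
Reagents that add atoms: none
Why: Hydrogenolysis of the five aryl benzyl ethers, which at 1 atm in a non-acidic solvent is much faster than cleavage of the two cyclic benzylic C–O bonds; no stereocentre is touched.

## Compound list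

1 | (2-bromoallyl)trimethylsilane [2-bromo-3-(trimethylsilyl)prop-1-ene] | C=C(Br)C[Si](C)(C)C | starting material
2 | methyl glyoxylate | COC(=O)C=O | starting material
3 | [3-(trimethylsilyl)prop-1-en-2-yl]magnesium bromide (not isolated) | C=C(C[Si](C)(C)C)[Mg]Br | intermediate
4 | methyl 2-hydroxy-3-[(trimethylsilyl)methyl]but-3-enoate (racemic) | COC(=O)C(O)C(=C)C[Si](C)(C)C | intermediate
5 | methyl 2-acetoxy-3-[(trimethylsilyl)methyl]but-3-enoate (racemic) | COC(=O)C(OC(C)=O)C(=C)C[Si](C)(C)C | intermediate
6 | 3,4-bis(benzyloxy)benzaldehyde | O=Cc1ccc(OCc2ccccc2)c(OCc2ccccc2)c1 | starting material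
7 | methyl (2S,3S)-2-[3,4-bis(benzyloxy)phenyl]-4-methylenetetrahydrofuran-3-carboxylate | C=C1CO[C@H](c2ccc(OCc3ccccc3)c(OCc3ccccc3)c2)[C@H]1C(=O)OC | intermediate
8 | 3,4,5-tris(benzyloxy)benzaldehyde | O=Cc1cc(OCc2ccccc2)c(OCc2ccccc2)c(OCc2ccccc2)c1 | starting material
9 | 1,2,3-tris(benzyloxy)-5-vinylbenzene | C=Cc1cc(OCc2ccccc2)c(OCc2ccccc2)c(OCc2ccccc2)c1 | intermediate
10 | methyl (2S,3S)-2-[3,4-bis(benzyloxy)phenyl]-4-[3,4,5-tris(benzyloxy)benzylidene]tetrahydrofuran-3-carboxylate (double-bond geometry left open) | C(c2cc(OCc3ccccc3)c(OCc3ccccc3)c(OCc3ccccc3)c2)=C1CO[C@H](c2ccc(OCc3ccccc3)c(OCc3ccccc3)c2)[C@H]1C(=O)OC | intermediate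
11 | (2S,3S)-2-[3,4-bis(benzyloxy)phenyl]-4-[3,4,5-tris(benzyloxy)benzylidene]tetrahydrofuran-3-carboxylic acid (double-bond geometry left open) | C(c2cc(OCc3ccccc3)c(OCc3ccccc3)c(OCc3ccccc3)c2)=C1CO[C@H](c2ccc(OCc3ccccc3)c(OCc3ccccc3)c2)[C@H]1C(=O)O | intermediate
12 | (1S,4S,5R,8S)-8-[3,4-bis(benzyloxy)phenyl]-4-[3,4,5-tris(benzyloxy)phenyl]-3,7-dioxabicyclo[3.3.0]octan-2-one | O=C1O[C@H](c2cc(OCc3ccccc3)c(OCc3ccccc3)c(OCc3ccccc3)c2)[C@H]2CO[C@H](c3ccc(OCc4ccccc4)c(OCc4ccccc4)c3)[C@@H]12 | intermediate
13 | (1S,4S,5R,8S)-8-(3,4-dihydroxyphenyl)-4-(3,4,5-trihydroxyphenyl)-3,7-dioxabicyclo[3.3.0]octan-2-one (CNP0290035.1) | O=C1O[C@H](c2cc(O)c(O)c(O)c2)[C@H]2CO[C@H](c3ccc(O)c(O)c3)[C@@H]12 | target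

## Step count and risk

Total step count: 8. Longest linear sequence: 7 (steps 1, 2, 3, 5, 6, 7, 8); step 4 is a one-step branch.

**Step 3 (key step).**
- What may go wrong: the ester-stabilized zwitterion is a much weaker nucleophile than the parent complex, and its addition to an electron-rich aldehyde may be reversible and unfavourable, so that protodesilylation or self-condensation of the donor outruns cycloaddition. If the C–C bond formation is reversible, face selection moves to the ring closure and the enantioselectivity may erode. The exocyclic double bond may drift into conjugation with the ester. A methyl carbonate leaving group or In(acac)3 as co-catalyst are first adjustments but do not change the approach.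
- Fallback (sets out from 6, returns at 7): the two bonds are made one after the other under auxiliary control. Aldehyde 6 is added at −78 °C to the dibutylboron enolate (Bu2BOTf, iPr2NEt, CH2Cl2) of (S)-4-benzyl-3-[3-(chloromethyl)but-3-enoyl]oxazolidin-2-one F1, which is obtained by N-acylation of (S)-4-benzyloxazolidin-2-one. The closed Zimmerman–Traxler transition state of this Evans aldol reaction should give the syn adduct (S)-4-benzyl-3-[(2S)-2-{(S)-[3,4-bis(benzyloxy)phenyl](hydroxy)methyl}-3-(chloromethyl)but-3-enoyl]oxazolidin-2-one F2, in which C8 and C1 already have the configuration of 7 (the syn aldol becomes the trans ring). Ag2O in CH2Cl2 then closes the ether by intramolecular displacement of the allylic chloride, giving (S)-4-benzyl-3-{[(2S,3S)-2-[3,4-bis(benzyloxy)phenyl]-4-methylenetetrahydrofuran-3-yl]carbonyl}oxazolidin-2-one F3. MeMgBr in MeOH at 0 °C exchanges the auxiliary for methoxide and gives 7.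

**Step 5.**
- What may go wrong: slow turnover at the hindered 1,1-disubstituted alkene, consumption of the styrene by homodimerization, and migration of the exocyclic double bond into the ring through ruthenium hydrides.
- Fallback (sets out from 7, returns at 12, replacing steps 5 to 7): the aryl group is brought in as a nucleophile. Hydroboration of 7 with 9-BBN from the face opposite the ester gives methyl (2S,3S,4R)-2-[3,4-bis(benzyloxy)phenyl]-4-[(9-borabicyclo[3.3.1]nonan-9-yl)methyl]tetrahydrofuran-3-carboxylate F4 (not isolated). NaBO3·4H2O oxidizes it to methyl (2S,3S,4S)-2-[3,4-bis(benzyloxy)phenyl]-4-(hydroxymethyl)tetrahydrofuran-3-carboxylate F5, which is oxidized at once with Dess–Martin periodinane to methyl (2S,3S,4R)-2-[3,4-bis(benzyloxy)phenyl]-4-formyltetrahydrofuran-3-carboxylate F6. [3,4,5-Tris(benzyloxy)phenyl]magnesium bromide F7 (from 5-bromo-1,2,3-tris(benzyloxy)benzene and Mg) adds to the aldehyde at −78 °C and the alkoxide closes onto the cis ester. A short treatment with TFA equilibrates C4 through the benzylic cation and gives 12.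

**Step 7.**
- What may go wrong: ionization of the C8–O7 benzylic ether next to the more electron-donating bis(benzyloxy)phenyl ring (epimerization or ring opening at C8); Friedel–Crafts attack of the C4 cation on the C8 aryl ring after protonation on the wrong face; sluggish protonation because the flanked para-benzyloxy group is twisted out of conjugation.
- Fallback (sets out from 11, returns at 12): the ring is closed by an electrophile instead of a proton. PhSeCl in CH2Cl2 at −78 °C effects selenolactonization of 11 to 8-[3,4-bis(benzyloxy)phenyl]-5-(phenylselanyl)-4-[3,4,5-tris(benzyloxy)phenyl]-3,7-dioxabicyclo[3.3.0]octan-2-one F8 (selenium on the ring-fusion carbon C5, C4 as either epimer). Bu3SnH and AIBN in toluene at 80 °C then replace selenium by hydrogen. The C5 radical can only take up hydrogen to give the cis-fused ring, and a C4 epimer, if present, is equilibrated with a trace of acid to 12.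

**Step 8.**
- What may go wrong: over-reduction by hydrogenolysis of the lactone C4–O3 or ether C8–O7 benzylic bonds once the phenols are free, and air oxidation of the product during isolation.
- Fallback (sets out from 12, returns at 13): Lewis-acid debenzylation with BCl3 and pentamethylbenzene as cation scavenger in CH2Cl2 at −78 °C, which uses no hydrogen and no metal surface; it makes no new compound (F0).

**Step 6.**
- What may go wrong: deprotonation at C1 during saponification, leading to migration of the double bond into conjugation with the carboxyl or to loss of the C1 configuration.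
- Fallback (sets out from 10, returns at 12): the separate hydrolysis is dropped. Ester 10 is treated with TFA containing a little water in CH2Cl2; the ester carbonyl oxygen captures the C4 cation and the resulting dialkoxycarbenium ion loses its methyl group as methanol on attack by water, giving 12 directly. It makes no new compound (F0).

## Further compounds

F1 | step 3 | (S)-4-benzyl-3-[3-(chloromethyl)but-3-enoyl]oxazolidin-2-one | C=C(CCl)CC(=O)N1[C@@H](Cc2ccccc2)COC1=O
F2 | step 3 | (S)-4-benzyl-3-[(2S)-2-{(S)-[3,4-bis(benzyloxy)phenyl](hydroxy)methyl}-3-(chloromethyl)but-3-enoyl]oxazolidin-2-one | O=C(N1[C@@H](Cc2ccccc2)COC1=O)[C@H]([C@H](O)c1ccc(OCc2ccccc2)c(OCc2ccccc2)c1)C(=C)CCl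
F3 | step 3 | (S)-4-benzyl-3-{[(2S,3S)-2-[3,4-bis(benzyloxy)phenyl]-4-methylenetetrahydrofuran-3-yl]carbonyl}oxazolidin-2-one | C=C1CO[C@H](c2ccc(OCc3ccccc3)c(OCc3ccccc3)c2)[C@H]1C(=O)N1[C@@H](Cc2ccccc2)COC1=O
F4 | step 5 | methyl (2S,3S,4R)-2-[3,4-bis(benzyloxy)phenyl]-4-[(9-borabicyclo[3.3.1]nonan-9-yl)methyl]tetrahydrofuran-3-carboxylate (not isolated) | B3(C[C@H]1CO[C@H](c2ccc(OCc5ccccc5)c(OCc5ccccc5)c2)[C@H]1C(=O)OC)C4CCCC3CCC4
F5 | step 5 | methyl (2S,3S,4S)-2-[3,4-bis(benzyloxy)phenyl]-4-(hydroxymethyl)tetrahydrofuran-3-carboxylate | OC[C@H]1CO[C@H](c2ccc(OCc3ccccc3)c(OCc3ccccc3)c2)[C@H]1C(=O)OC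
F6 | step 5 | methyl (2S,3S,4R)-2-[3,4-bis(benzyloxy)phenyl]-4-formyltetrahydrofuran-3-carboxylate | O=C[C@H]1CO[C@H](c2ccc(OCc3ccccc3)c(OCc3ccccc3)c2)[C@H]1C(=O)OC
F7 | step 5 | [3,4,5-tris(benzyloxy)phenyl]magnesium bromide | Br[Mg]c1cc(OCc2ccccc2)c(OCc2ccccc2)c(OCc2ccccc2)c1
F8 | step 7 | 8-[3,4-bis(benzyloxy)phenyl]-5-(phenylselanyl)-4-[3,4,5-tris(benzyloxy)phenyl]-3,7-dioxabicyclo[3.3.0]octan-2-one (C1 and C8 as in 12, selenium on C5, C4 as either epimer) | O=C1OC(c2cc(OCc3ccccc3)c(OCc3ccccc3)c(OCc3ccccc3)c2)[C@@]2([Se]c3ccccc3)CO[C@H](c3ccc(OCc4ccccc4)c(OCc4ccccc4)c3)[C@@H]12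
F0 | step 8 | none | none
F0 | step 6 | none | none
A1 | alternative 1 | (2R,3R)-2-[3-(benzyloxy)-4-hydroxybenzyl]-3-[3,5-bis(benzyloxy)-4-hydroxybenzyl]-4-hydroxy-N,N-dimethylbutanamide | CN(C)C(=O)[C@H](Cc1ccc(O)c(OCc2ccccc2)c1)[C@H](CO)Cc1cc(OCc2ccccc2)c(O)c(OCc2ccccc2)c1
A2 | alternative 1 | (1S,4S,5R,8S)-8-[3-(benzyloxy)-4-hydroxyphenyl]-4-[3,5-bis(benzyloxy)-4-hydroxyphenyl]-3,7-dioxabicyclo[3.3.0]octan-2-one | O=C1O[C@H](c2cc(OCc3ccccc3)c(O)c(OCc3ccccc3)c2)[C@H]2CO[C@H](c3ccc(O)c(OCc4ccccc4)c3)[C@@H]12
A3 | alternative 2 | 2-[(1E,3S)-3-[3,4-bis(benzyloxy)phenyl]-3-{[(2E)-3-[3,4,5-tris(benzyloxy)phenyl]prop-2-en-1-yl]oxy}prop-1-en-1-yl]-4,4,5,5-tetramethyl-1,3,2-dioxaborolane | CC1(C)OB(/C=C/[C@H](OC/C=C/c2cc(OCc3ccccc3)c(OCc3ccccc3)c(OCc3ccccc3)c2)c2ccc(OCc3ccccc3)c(OCc3ccccc3)c2)OC1(C)C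
A4 | alternative 2 | 2-[3,4-bis(benzyloxy)phenyl]-6-[3,4,5-tris(benzyloxy)phenyl]-3-oxabicyclo[3.2.0]heptan-7-yl pinacol boronate (boron-bearing carbon as either epimer) | CC1(C)OB(C2[C@H](c4cc(OCc5ccccc5)c(OCc5ccccc5)c(OCc5ccccc5)c4)[C@H]3CO[C@H](c4ccc(OCc5ccccc5)c(OCc5ccccc5)c4)[C@@H]23)OC1(C)C
A5 | alternative 3 | (S)-5-[3,4,5-tris(benzyloxy)phenyl]furan-2(5H)-one | O=C1O[C@H](c2cc(OCc3ccccc3)c(OCc3ccccc3)c(OCc3ccccc3)c2)C=C1
A6 | alternative 3 | ({[3,4-bis(benzyloxy)phenyl](chloro)methoxy}methyl)trimethylsilane | C[Si](C)(C)COC(Cl)c1ccc(OCc2ccccc2)c(OCc2ccccc2)c1
A7 | alternative 3 | (1S,4S,5R,8S)-8-[3,4-bis(benzyloxy)phenyl]-4-[3,4,5-tris(benzyloxy)phenyl]-3,7-dioxabicyclo[3.3.0]octan-2-one (identical with 12) | O=C1O[C@H](c2cc(OCc3ccccc3)c(OCc3ccccc3)c(OCc3ccccc3)c2)[C@H]2CO[C@H](c3ccc(OCc4ccccc4)c(OCc4ccccc4)c3)[C@@H]12
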